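**Plan**
- Retrosynthesis: O1–C2 is cut first, which opens ring C to a racemic C2 carbinol. The carbinol goes back to the ketone, the two prenyl groups to C-allyl groups at C8 and C2' (cross metathesis), these to O-allyl ethers at O7 and O3' (two Claisen rearrangements), and the C3–C4 bond is cut last (Claisen–Schmidt condensation of a ring A aldehyde with a ring B methyl ketone).
- Enabling feature: the 4'-OH of ring B is para to C1', the carbon that carries C2. Loss of the C2 hydroxyl therefore gives a ring B para-quinone methide (C4'=O, exocyclic C1'=C2), and the C8a hydroxyl of ring A can add to C2 through a six-membered transition state.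
- Forward: each aromatic piece is mono-O-allylated, the two are condensed to the diarylpropenone, the enone is reduced, both allyl groups are moved from O to C and turned into prenyl groups, the ketone is reduced, and ring C, the only ring that is built, is closed last.
- Stereochemistry: C2 is the only stereocenter. It is set in the last step by a chiral phosphoric acid, which takes both enantiomers of the carbinol through the planar quinone methide to the (2S)-flavan.
- No protecting groups are used: the two allyl ethers mask O7 and O3' in the base-mediated steps and then become the carbon skeletons of the prenyl groups.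

Key step: step 8

Remark: flavan numbering of the target (O1, C2–C4, C4a–C8a, C1'–C6') is used for all intermediates.
Assumption: 2,4-dihydroxy-5-methoxybenzaldehyde is taken as a catalogue compound.
Assumption: the sense of induction of the phosphoric acid cannot be predicted with certainty; (R)-TRIP is written, and its enantiomer is used instead if screening shows the opposite sense.

**Step 1**
Reactants: 1 2,4-dihydroxy-5-methoxybenzaldehyde; 2 allyl bromide
Product: 3 2-hydroxy-5-methoxy-4-(prop-2-en-1-yloxy)benzaldehyde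
Conditions: allyl bromide (1.05 equiv), K2CO3 (1.1 equiv), acetone, 50 °C
Reagents that add atoms: allyl bromide, C=CCBr
Why: Regioselective Williamson etherification: the 2-OH is held in a hydrogen bond to the aldehyde and is less acidic, so one equivalent of base and halide should alkylate the 4-OH.

**Step 2**
Reactants: 4 1-(3,4-dihydroxyphenyl)ethan-1-one (3,4-dihydroxyacetophenone); 2 allyl bromide
Product: 6 1-[4-hydroxy-3-(prop-2-en-1-yloxy)phenyl]ethan-1-one, via disodium catecholate 5 (not isolated)
Conditions: NaH (2.1 equiv), DMSO, 20 °C; then allyl bromide (1.0 equiv); aq. HCl work-up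
Reagents that add atoms: allyl bromide, C=CCBr
Why: Regioselective Williamson etherification through the catecholate dianion: with both hydroxyls deprotonated, the 3-oxide, which is not conjugated with the para acetyl group, is the more nucleophilic oxygen and should take up the single equivalent of allyl bromide.

**Step 3**
Reactants: 3 2-hydroxy-5-methoxy-4-(prop-2-en-1-yloxy)benzaldehyde; 6 1-[4-hydroxy-3-(prop-2-en-1-yloxy)phenyl]ethan-1-one
Product: 7 (E)-1-[4-hydroxy-3-(prop-2-en-1-yloxy)phenyl]-3-[2-hydroxy-5-methoxy-4-(prop-2-en-1-yloxy)phenyl]prop-2-en-1-one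
Conditions: KOH (50% aq., excess), EtOH, 20 to 50 °C, argon; AcOH to pH 5 at 0 °C
Reagents that add atoms: none
Why: Claisen–Schmidt aldol condensation: excess hydroxide forms the enolate of the ketone phenoxide, the aldol adduct dehydrates to the conjugated (E)-enone, and aryl allyl ethers are inert to aqueous alcoholic KOH.

**Step 4**
Reactants: 7 (E)-1-[4-hydroxy-3-(prop-2-en-1-yloxy)phenyl]-3-[2-hydroxy-5-methoxy-4-(prop-2-en-1-yloxy)phenyl]prop-2-en-1-one
Product: 8 1-[4-hydroxy-3-(prop-2-en-1-yloxy)phenyl]-3-[2-hydroxy-5-methoxy-4-(prop-2-en-1-yloxy)phenyl]propan-1-one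
Conditions: [(Ph3P)CuH]6 (5 mol %), PhMe2SiH (4 equiv), t-BuOH (3 equiv), toluene, 20 °C; then K2CO3, MeOH, 0 °C
Reagents that add atoms: none
Why: Stryker-type conjugate reduction: phosphine-ligated CuH, regenerated by the silane, delivers hydride to C4 of the enone and t-BuOH protonates the copper enolate, while the aryl ketone and the unactivated allyl C=C bonds should not react; phenols silylated in the flask are freed in the basic methanol treatment.

**Step 5**
Reactants: 8 1-[4-hydroxy-3-(prop-2-en-1-yloxy)phenyl]-3-[2-hydroxy-5-methoxy-4-(prop-2-en-1-yloxy)phenyl]propan-1-one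
Product: 9 1-[3,4-dihydroxy-2-(prop-2-en-1-yl)phenyl]-3-[2,4-dihydroxy-5-methoxy-3-(prop-2-en-1-yl)phenyl]propan-1-one
Conditions: N,N-diethylaniline, 190 °C, argon
Reagents that add atoms: none
Why: Two aromatic Claisen rearrangements ([3,3]-sigmatropic shift, then tautomerisation): the O7 allyl group can only go to C8 because the other ortho carbon C6 carries the methoxy group and the para carbon C4a carries the chain, and the O3' allyl group should go to C2' because the other ortho carbon C4' carries oxygen.

**Step 6**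
Reactants: 9 1-[3,4-dihydroxy-2-(prop-2-en-1-yl)phenyl]-3-[2,4-dihydroxy-5-methoxy-3-(prop-2-en-1-yl)phenyl]propan-1-one; 10 2-methylbut-2-ene
Product: 11 1-[3,4-dihydroxy-2-(3-methylbut-2-en-1-yl)phenyl]-3-[2,4-dihydroxy-5-methoxy-3-(3-methylbut-2-en-1-yl)phenyl]propan-1-one
Conditions: (H2IMes)(PCy3)Cl2Ru=CHPh (second-generation Grubbs catalyst, 2 × 5 mol %), 2-methylbut-2-ene (large excess), CH2Cl2, 40 °C, sealed tube, argon
Reagents that add atoms: 2-methylbut-2-ene, CC=C(C)C
Why: Olefin cross metathesis of the two terminal allyl groups with a large excess of 2-methylbut-2-ene should give the trisubstituted prenyl alkenes and propene, a routine conversion of C-allyl phenols that tolerates free hydroxyl and ketone groups.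

**Step 7**
Reactants: 11 1-[3,4-dihydroxy-2-(3-methylbut-2-en-1-yl)phenyl]-3-[2,4-dihydroxy-5-methoxy-3-(3-methylbut-2-en-1-yl)phenyl]propan-1-one
Product: 12 rac-1-[3,4-dihydroxy-2-(3-methylbut-2-en-1-yl)phenyl]-3-[2,4-dihydroxy-5-methoxy-3-(3-methylbut-2-en-1-yl)phenyl]propan-1-ol
Conditions: NaBH4 (excess), MeOH/THF, 0 to 20 °C, argon; pH 7 phosphate buffer work-up, no chromatography on silica, used at once
Reagents that add atoms: none
Why: Borohydride reduction of the aryl ketone should give the racemic benzylic alcohol without touching the trisubstituted alkenes; the configuration of the carbinol does not matter because step 8 erases it.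

**Step 8**
Reactants: 12 rac-1-[3,4-dihydroxy-2-(3-methylbut-2-en-1-yl)phenyl]-3-[2,4-dihydroxy-5-methoxy-3-(3-methylbut-2-en-1-yl)phenyl]propan-1-ol
Product: 14 (2S)-2-[3,4-dihydroxy-2-(3-methylbut-2-en-1-yl)phenyl]-6-methoxy-8-(3-methylbut-2-en-1-yl)-3,4-dihydro-2H-chromen-7-ol, via para-quinone methide 13 (not isolated)
Conditions: (R)-TRIP [(R)-3,3'-bis(2,4,6-triisopropylphenyl)-1,1'-binaphthyl-2,2'-diyl hydrogen phosphate] (10 mol %), 5 Å molecular sieves, CH2Cl2, 0 °C, argon
Reagents that add atoms: none
Why: Proposed new method: the chiral phosphoric acid hydrogen-bonds the benzylic hydroxyl and the para 4'-OH of ring B and expels water to give the para-quinone methide 13 (C4'=O, exocyclic C1'=C2), so both enantiomers of 12 converge on one planar intermediate. The closest known reaction types are the phosphoric acid-catalysed enantioconvergent 1,6-addition of nucleophiles to para-quinone methides formed in situ from racemic para-hydroxybenzyl alcohols and the racemic acid-mediated closure of 1,3-diarylpropanols to flavans; what is new is an intramolecular phenol oxygen as the nucleophile on an alkyl-substituted methide. Ring C closes by a 6-exo-trig oxa-1,6-addition of the C8a hydroxyl to the methide carbon C2, and rearomatisation of ring B drives it. The C2 stereocenter is under catalyst control: the phosphate should bridge the 3'-OH/4'-C=O end of the quinone methide and the O–H of the attacking phenol, so that a 2,4,6-triisopropylphenyl group shields one face of C2. The step needs attack by oxygen and not by a prenyl alkene, and reaction at C2 only; this is secured because C2 is the only benzylic carbon para to a free hydroxyl, only the C8a oxygen reaches it through a six-membered transition state, and a weak acid at 0 °C should not protonate trisubstituted alkenes. Low temperature and short contact are used to keep the product ether from re-ionising.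

**Compound list**
1 | 2,4-dihydroxy-5-methoxybenzaldehyde | COc1cc(C=O)c(O)cc1O | starting material
2 | allyl bromide (3-bromoprop-1-ene) | C=CCBr | starting material
3 | 2-hydroxy-5-methoxy-4-(prop-2-en-1-yloxy)benzaldehyde | COc1cc(C=O)c(O)cc1OCC=C | intermediate
4 | 1-(3,4-dihydroxyphenyl)ethan-1-one | CC(=O)c1ccc(O)c(O)c1 | starting material
5 | disodium 4-acetylbenzene-1,2-bis(olate) (not isolated) | CC(=O)c1ccc([O-])c([O-])c1.[Na+].[Na+] | intermediate
6 | 1-[4-hydroxy-3-(prop-2-en-1-yloxy)phenyl]ethan-1-one | CC(=O)c1ccc(O)c(OCC=C)c1 | intermediate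
7 | (E)-1-[4-hydroxy-3-(prop-2-en-1-yloxy)phenyl]-3-[2-hydroxy-5-methoxy-4-(prop-2-en-1-yloxy)phenyl]prop-2-en-1-one | COc1cc(/C=C/C(=O)c2ccc(O)c(OCC=C)c2)c(O)cc1OCC=C | intermediate
8 | 1-[4-hydroxy-3-(prop-2-en-1-yloxy)phenyl]-3-[2-hydroxy-5-methoxy-4-(prop-2-en-1-yloxy)phenyl]propan-1-one | COc1cc(CCC(=O)c2ccc(O)c(OCC=C)c2)c(O)cc1OCC=C | intermediate
9 | 1-[3,4-dihydroxy-2-(prop-2-en-1-yl)phenyl]-3-[2,4-dihydroxy-5-methoxy-3-(prop-2-en-1-yl)phenyl]propan-1-one | COc1cc(CCC(=O)c2ccc(O)c(O)c2CC=C)c(O)c(CC=C)c1O | intermediate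
10 | 2-methylbut-2-ene | CC=C(C)C | starting material
11 | 1-[3,4-dihydroxy-2-(3-methylbut-2-en-1-yl)phenyl]-3-[2,4-dihydroxy-5-methoxy-3-(3-methylbut-2-en-1-yl)phenyl]propan-1-one | COc1cc(CCC(=O)c2ccc(O)c(O)c2CC=C(C)C)c(O)c(CC=C(C)C)c1O | intermediate
12 | rac-1-[3,4-dihydroxy-2-(3-methylbut-2-en-1-yl)phenyl]-3-[2,4-dihydroxy-5-methoxy-3-(3-methylbut-2-en-1-yl)phenyl]propan-1-ol (racemate) | COc1cc(CCC(O)c2ccc(O)c(O)c2CC=C(C)C)c(O)c(CC=C(C)C)c1O | intermediate
13 | 4-{3-[2,4-dihydroxy-5-methoxy-3-(3-methylbut-2-en-1-yl)phenyl]propylidene}-2-hydroxy-3-(3-methylbut-2-en-1-yl)cyclohexa-2,5-dien-1-one (not isolated) | O=C1C=CC(=CCCc2cc(OC)c(O)c(CC=C(C)C)c2O)C(CC=C(C)C)=C1O | intermediate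
14 | (2S)-2-[3,4-dihydroxy-2-(3-methylbut-2-en-1-yl)phenyl]-6-methoxy-8-(3-methylbut-2-en-1-yl)-3,4-dihydro-2H-chromen-7-ol | COc1cc2c(c(CC=C(C)C)c1O)O[C@H](c1ccc(O)c(O)c1CC=C(C)C)CC2 | target

**Step count and risks**
Total step count: 8. Longest linear sequence: 7 steps (step 1 or step 2, then steps 3 to 8).

Steps most likely to fail:

1. Step 8. The enantiomeric purity may be eroded by uncatalysed background closure or by re-ionisation of the product ether under the acid. The quinone methide may also lose a proton from C3 (elimination to the styrene), or C2 may be captured by the neighbouring prenyl alkene. The fallback uses known chemistry, sets out from 8 and returns at 14. Selective tosylation of the more acidic 4'-hydroxyl, which is para to the ketone (TsCl, K2CO3, acetone, 0 °C), should give the 4'-O-tosyl ketone F1. CBS reduction ((S)-2-methyl-CBS-oxazaborolidine, BH3·SMe2, THF, −20 °C) should give the (R)-carbinol F2. Mitsunobu closure (PPh3, DIAD, THF, 0 °C) forms the O1–C2 bond with inversion and should give the (2S)-flavan bis(allyl ether) F3; the sulfonate blocks quinone methide formation and keeps the displacement on an SN2 course. Double Claisen rearrangement (1,2-dichlorobenzene, 190 °C) should give the diallyl flavan F4, and cross metathesis with 10 as in step 6 the bis-prenyl tosylate F5. Mg in MeOH at 20 °C removes the tosyl group and gives 14.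

2. Step 3. Conversion may be low because both partners react as phenoxides, which gives a deactivated aldehyde and a dianionic enolate. The two hydroxyls are left free on purpose, since an allyl group on O8a or O4' would rearrange to C8 or C5' in step 5. The fallback sets out from 3 and 6 and returns at 8. Both free phenols are capped (MOMCl, i-Pr2NEt, CH2Cl2) to give the MOM-protected aldehyde F6 and the MOM-protected ketone F7. Claisen–Schmidt condensation (KOH, EtOH) should give the chalcone F8, and conjugate reduction as in step 4 the saturated ketone F9. HCl (2 M) in MeOH at 40 °C, to which aryl allyl ethers are stable, removes both MOM groups and gives 8.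

3. Step 6. The free catechol may deactivate the ruthenium carbene, and ruthenium hydride species may move the allyl double bonds into conjugation with the rings before metathesis. The fallback sets out from 9 and returns at 11. Peracetylation (Ac2O, pyridine) should give the tetraacetate F10, cross metathesis with 10 under the conditions of step 6 the bis-prenyl tetraacetate F11, and methanolysis (K2CO3, MeOH, 0 °C, argon) gives 11.

**Further compounds**
F1 | step 8 | 4-{3-[2-hydroxy-5-methoxy-4-(prop-2-en-1-yloxy)phenyl]propanoyl}-2-(prop-2-en-1-yloxy)phenyl 4-methylbenzenesulfonate | COc1cc(CCC(=O)c2ccc(OS(=O)(=O)c3ccc(C)cc3)c(OCC=C)c2)c(O)cc1OCC=C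
F2 | step 8 | 4-{(1R)-1-hydroxy-3-[2-hydroxy-5-methoxy-4-(prop-2-en-1-yloxy)phenyl]propyl}-2-(prop-2-en-1-yloxy)phenyl 4-methylbenzenesulfonate | COc1cc(CC[C@@H](O)c2ccc(OS(=O)(=O)c3ccc(C)cc3)c(OCC=C)c2)c(O)cc1OCC=C
F3 | step 8 | 4-[(2S)-6-methoxy-7-(prop-2-en-1-yloxy)-3,4-dihydro-2H-chromen-2-yl]-2-(prop-2-en-1-yloxy)phenyl 4-methylbenzenesulfonate | COc1cc2c(cc1OCC=C)O[C@H](c1ccc(OS(=O)(=O)c3ccc(C)cc3)c(OCC=C)c1)CC2
F4 | step 8 | 2-hydroxy-4-[(2S)-7-hydroxy-6-methoxy-8-(prop-2-en-1-yl)-3,4-dihydro-2H-chromen-2-yl]-3-(prop-2-en-1-yl)phenyl 4-methylbenzenesulfonate | COc1cc2c(c(CC=C)c1O)O[C@H](c1ccc(OS(=O)(=O)c3ccc(C)cc3)c(O)c1CC=C)CC2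
F5 | step 8 | 2-hydroxy-4-[(2S)-7-hydroxy-6-methoxy-8-(3-methylbut-2-en-1-yl)-3,4-dihydro-2H-chromen-2-yl]-3-(3-methylbut-2-en-1-yl)phenyl 4-methylbenzenesulfonate | COc1cc2c(c(CC=C(C)C)c1O)O[C@H](c1ccc(OS(=O)(=O)c3ccc(C)cc3)c(O)c1CC=C(C)C)CC2
F6 | step 3 | 5-methoxy-2-(methoxymethoxy)-4-(prop-2-en-1-yloxy)benzaldehyde | COCOc1cc(OCC=C)c(OC)cc1C=O
F7 | step 3 | 1-[4-(methoxymethoxy)-3-(prop-2-en-1-yloxy)phenyl]ethan-1-one | CC(=O)c1ccc(OCOC)c(OCC=C)c1
F8 | step 3 | (E)-3-[5-methoxy-2-(methoxymethoxy)-4-(prop-2-en-1-yloxy)phenyl]-1-[4-(methoxymethoxy)-3-(prop-2-en-1-yloxy)phenyl]prop-2-en-1-one | COCOc1cc(OCC=C)c(OC)cc1/C=C/C(=O)c1ccc(OCOC)c(OCC=C)c1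
F9 | step 3 | 3-[5-methoxy-2-(methoxymethoxy)-4-(prop-2-en-1-yloxy)phenyl]-1-[4-(methoxymethoxy)-3-(prop-2-en-1-yloxy)phenyl]propan-1-one | COCOc1cc(OCC=C)c(OC)cc1CCC(=O)c1ccc(OCOC)c(OCC=C)c1
F10 | step 6 | 4-{3-[2,4-diacetoxy-5-methoxy-3-(prop-2-en-1-yl)phenyl]propanoyl}-3-(prop-2-en-1-yl)-1,2-phenylene diacetate | COc1cc(CCC(=O)c2ccc(OC(C)=O)c(OC(C)=O)c2CC=C)c(OC(C)=O)c(CC=C)c1OC(C)=O
F11 | step 6 | 4-{3-[2,4-diacetoxy-5-methoxy-3-(3-methylbut-2-en-1-yl)phenyl]propanoyl}-3-(3-methylbut-2-en-1-yl)-1,2-phenylene diacetate | COc1cc(CCC(=O)c2ccc(OC(C)=O)c(OC(C)=O)c2CC=C(C)C)c(OC(C)=O)c(CC=C(C)C)c1OC(C)=O
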